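The dihydroxychroman half is cut across its benzene ring. Ring C carries oxygen at C5, C7 and C8a and the acyl chain at C6, a pattern that maps onto a 1,1,3-trioxygenated diene (C7, C8, C8a, C4a, with the O1–C8a enol ether already part of pyran ring D) and an acyl alkoxy alkyne (C5, C6). One cycloaddition with loss of methanol forms C4a–C5 and C6–C7, builds ring C as an arene and joins both halves. The precursors are a dihydropyranyl silyl ketene acetal and the 3-ethoxy ynone of the chroman side chain; the ethyl ether is then cleaved by chelation before the silyl ether is removed.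

Key step: step 7

Remark: 6,6-dimethyltetrahydro-2H-pyran-2-one, methyl 3-(4-hydroxyphenyl)propanoate and ethoxyacetylene (hexane solution) are taken as purchasable; atom labels follow chroman numbering (O1, C2–C4, C4a, C5–C8, C8a).

Step 1
Reactants: 1 6,6-dimethyltetrahydro-2H-pyran-2-one; 2 methyl acetate
Product: 4 methyl 2-(2-hydroxy-6,6-dimethyltetrahydro-2H-pyran-2-yl)acetate, via methyl lithioacetate 3 (not isolated)
Conditions: LiN(iPr)2 (2.2 equiv), 2 (2.2 equiv), THF, −78 °C; then 1, −78 → −40 °C; aq. NH4Cl
Reagents that add atoms: none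
Why: Crossed Claisen-type acylation: the lithium enolate of methyl acetate adds to the lactone carbonyl, the second equivalent of enolate stores the product as its β-keto ester enolate so that no second addition occurs, and on work-up the δ-hydroxy β-keto ester closes to the lactol, favoured by the gem-dimethyl group.

Step 2
Reactants: 4 methyl 2-(2-hydroxy-6,6-dimethyltetrahydro-2H-pyran-2-yl)acetate
Product: 5 methyl (2E)-2-(6,6-dimethyltetrahydro-2H-pyran-2-ylidene)acetate
Conditions: TsOH·H2O (5 mol %), toluene, 4 Å MS, rt
Reagents that add atoms: none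
Why: Acid-catalysed dehydration of the lactol through its cyclic oxocarbenium ion, which loses the acidic proton next to the ester to give the conjugated β-alkoxyacrylate, expected as the more stable E isomer under equilibrating conditions; the geometry and any endocyclic alkene isomer are immaterial because both lead to the same dienolate in step 3.

Step 3
Reactants: 5 methyl (2E)-2-(6,6-dimethyltetrahydro-2H-pyran-2-ylidene)acetate
Product: 7 tert-butyl{[(1Z)-2-(6,6-dimethyl-5,6-dihydro-4H-pyran-2-yl)-1-methoxyethenyl]oxy}dimethylsilane, via lithium dienolate 6 (not isolated)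
Conditions: LiN(iPr)2, THF, −78 °C; then tBuMe2SiCl, DMPU, −78 → 0 °C; non-aqueous work-up, bulb-to-bulb distillation
Reagents that add atoms: tert-butyldimethylsilyl chloride, CC(C)(C)[Si](C)(C)Cl
Why: γ-Deprotonation of the β-alkoxyacrylate at ring C3, which lies cis to the ester, gives the extended lithium dienolate, and the silyl chloride in the presence of DMPU traps it on oxygen (silyl ketene acetal formation, the standard entry to 1,1,3-trioxygenated dienes), which moves the double bond into the ring.

Step 4
Reactants: 8 methyl 3-(4-hydroxyphenyl)propanoate; 9 isoprene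
Product: 10 methyl 3-(2,2-dimethylchroman-6-yl)propanoate
Conditions: 9 (2 equiv), AgOTf (5 mol %), ClCH2CH2Cl, rt → 40 °C
Reagents that add atoms: none
Why: Chroman annulation by Friedel–Crafts ortho-prenylation followed by Markovnikov hydroalkoxylation: with the para position blocked the prenyl cation equivalent can only attack ortho to the hydroxyl, and the phenol oxygen then adds to the tertiary carbon of the trisubstituted alkene to close the 2,2-dimethylpyran ring.

Step 5
Reactants: 10 methyl 3-(2,2-dimethylchroman-6-yl)propanoate
Product: 11 3-(2,2-dimethylchroman-6-yl)-N-methoxy-N-methylpropanamide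
Conditions: MeNH(OMe)·HCl, iPrMgCl, THF, −20 → 0 °C; aq. NH4Cl
Reagents that add atoms: N,O-dimethylhydroxylamine hydrochloride, CNOC.Cl
Why: Weinreb amide formation by direct aminolysis of the methyl ester with the chloromagnesium amide made from the amine salt and iPrMgCl, which leaves the aryl alkyl ether untouched.

Step 6
Reactants: 12 ethoxyacetylene; 11 3-(2,2-dimethylchroman-6-yl)-N-methoxy-N-methylpropanamide
Product: 14 5-(2,2-dimethylchroman-6-yl)-1-ethoxypent-1-yn-3-one, via lithium ethoxyacetylide 13 (not isolated)
Conditions: 12, nBuLi, THF, −78 °C; then 11, −78 → −40 °C; cold aq. NH4Cl, rapid extraction, used promptly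
Reagents that add atoms: none
Why: Weinreb ketone synthesis: the lithium acetylide adds once, the five-membered N-methoxy chelate holds the tetrahedral adduct until the cold, nearly neutral quench, and the sensitive 3-ethoxy ynone is therefore released only at work-up, away from strong base and acid.

Step 7
Reactants: 7 tert-butyl{[(1Z)-2-(6,6-dimethyl-5,6-dihydro-4H-pyran-2-yl)-1-methoxyethenyl]oxy}dimethylsilane; 14 5-(2,2-dimethylchroman-6-yl)-1-ethoxypent-1-yn-3-one
Product: 16 1-[7-(tert-butyldimethylsilyloxy)-5-ethoxy-2,2-dimethylchroman-6-yl]-3-(2,2-dimethylchroman-6-yl)propan-1-one, via cyclohexa-1,4-diene cycloadduct 15 (not isolated)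
Conditions: 7 (1.5 equiv), toluene (1 M), 70 °C, sealed tube; then pyridinium p-toluenesulfonate (cat.), CH2Cl2, rt
Reagents that add atoms: none
Why: Proposed new method: C4a of the diene is its electron-richest carbon, because O1 on C8a pushes into it directly and the two oxygens on C7 do so through the conjugated chain, and it should bond to the alkyne carbon that bears the ethoxy group, the β-position of the ynone, either within an unsymmetrical concerted (4+2) transition state or as a vinylogous Mukaiyama–Michael addition whose allenolate then closes from C6 onto the silylated ester carbon C7. The nearest established reaction is the Diels–Alder benzannulation of 1,1,3-trioxygenated silyl dienes with acetylenic ketones and esters; what is untested is a dienophile whose β-carbon carries a donor alkoxy group. Ring C forms by intermolecular (4+2) annulation onto ring D, which in the stepwise picture ends with a 6-exo-trig Claisen-type closure. Cyclohexa-1,4-diene 15 has sp3 centres only at C4a and C7, and acid-assisted 1,4-loss of methanol across them flattens both, so no stereocentre has to be controlled and the silyl ether stays on C7. The only selectivity needed is the orientation (C4a with C5, C7 with C6), which the donor character of the far diene terminus and the acceptor polarisation of the ynone jointly dictate. The bath is kept well below the temperature at which 1-ethoxyalkynes extrude ethene to give ketenes.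

Step 8
Reactants: 16 1-[7-(tert-butyldimethylsilyloxy)-5-ethoxy-2,2-dimethylchroman-6-yl]-3-(2,2-dimethylchroman-6-yl)propan-1-one
Product: 17 1-[7-(tert-butyldimethylsilyloxy)-5-hydroxy-2,2-dimethylchroman-6-yl]-3-(2,2-dimethylchroman-6-yl)propan-1-one
Conditions: BCl3 (1 M in CH2Cl2, 1.5 equiv), CH2Cl2, −78 → −20 °C; aq. NaHCO3
Reagents that add atoms: none
Why: Chelation-assisted aryl ether cleavage: BCl3 bridges the ketone oxygen and the neighbouring ethoxy oxygen and chloride removes the ethyl group by SN2 attack, and this is done before desilylation so that the carbonyl is still free for that chelate (a boron phenoxide on O7 would occupy it), while the unassisted tertiary ethers of both chromans and the bulky, weakly basic silyl ether should survive at low temperature.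

Step 9
Reactants: 17 1-[7-(tert-butyldimethylsilyloxy)-5-hydroxy-2,2-dimethylchroman-6-yl]-3-(2,2-dimethylchroman-6-yl)propan-1-one
Product: 18 1-(5,7-dihydroxy-2,2-dimethylchroman-6-yl)-3-(2,2-dimethylchroman-6-yl)propan-1-one
Conditions: Bu4NF, AcOH, THF, 0 °C
Reagents that add atoms: none
Why: Fluoride-induced desilylation of the aryl silyl ether, driven by Si–F bond formation and buffered with acetic acid so that the ketone and the phenols meet no strong base.

Compound list
1 | 6,6-dimethyltetrahydro-2H-pyran-2-one | CC1(C)CCCC(=O)O1 | starting material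
2 | methyl acetate | COC(C)=O | starting material
3 | methyl lithioacetate (lithium enolate of 2, formed in the flask) | COC(=C)O[Li] | intermediate
4 | methyl 2-(2-hydroxy-6,6-dimethyltetrahydro-2H-pyran-2-yl)acetate (racemic lactol, in equilibrium with the open-chain hydroxy keto ester) | COC(=O)CC1(O)CCCC(C)(C)O1 | intermediate
5 | methyl (2E)-2-(6,6-dimethyltetrahydro-2H-pyran-2-ylidene)acetate | COC(=O)/C=C1\CCCC(C)(C)O1 | intermediate
6 | lithium dienolate of 5 (O–Li cis to the pyranyl group, formed in the flask) | CO\C(O[Li])=C\C1=CCCC(C)(C)O1 | intermediate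
7 | tert-butyl{[(1Z)-2-(6,6-dimethyl-5,6-dihydro-4H-pyran-2-yl)-1-methoxyethenyl]oxy}dimethylsilane | CO\C(O[Si](C)(C)C(C)(C)C)=C\C1=CCCC(C)(C)O1 | intermediate
8 | methyl 3-(4-hydroxyphenyl)propanoate | COC(=O)CCc1ccc(O)cc1 | starting material
9 | isoprene (2-methylbuta-1,3-diene) | CC(=C)C=C | starting material
10 | methyl 3-(2,2-dimethylchroman-6-yl)propanoate | COC(=O)CCc1ccc2OC(C)(C)CCc2c1 | intermediate
11 | 3-(2,2-dimethylchroman-6-yl)-N-methoxy-N-methylpropanamide | CON(C)C(=O)CCc1ccc2OC(C)(C)CCc2c1 | intermediate
12 | ethoxyacetylene | CCOC#C | starting material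
13 | lithium ethoxyacetylide (formed in the flask) | CCOC#C[Li] | intermediate
14 | 5-(2,2-dimethylchroman-6-yl)-1-ethoxypent-1-yn-3-one | CCOC#CC(=O)CCc1ccc2OC(C)(C)CCc2c1 | intermediate
15 | 1-[7-(tert-butyldimethylsilyloxy)-5-ethoxy-7-methoxy-2,2-dimethyl-3,4,4a,7-tetrahydro-2H-chromen-6-yl]-3-(2,2-dimethylchroman-6-yl)propan-1-one (mixture of diastereomers at C4a and C7, both centres lost on aromatisation) | CCOC1=C(C(=O)CCc2ccc3OC(C)(C)CCc3c2)C(OC)(O[Si](C)(C)C(C)(C)C)C=C2OC(C)(C)CCC21 | intermediate
16 | 1-[7-(tert-butyldimethylsilyloxy)-5-ethoxy-2,2-dimethylchroman-6-yl]-3-(2,2-dimethylchroman-6-yl)propan-1-one | CCOc1c(C(=O)CCc2ccc3OC(C)(C)CCc3c2)c(O[Si](C)(C)C(C)(C)C)cc2OC(C)(C)CCc12 | intermediate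
17 | 1-[7-(tert-butyldimethylsilyloxy)-5-hydroxy-2,2-dimethylchroman-6-yl]-3-(2,2-dimethylchroman-6-yl)propan-1-one | CC(C)(C)[Si](C)(C)Oc1cc2OC(C)(C)CCc2c(O)c1C(=O)CCc1ccc2OC(C)(C)CCc2c1 | intermediate
18 | 1-(5,7-dihydroxy-2,2-dimethylchroman-6-yl)-3-(2,2-dimethylchroman-6-yl)propan-1-one (no stereocentre) | CC1(C)CCc2cc(CCC(=O)c3c(O)cc4c(c3O)CCC(C)(C)O4)ccc2O1 | target

Total step count: 9.
Longest linear sequence: 6 steps (steps 4, 5, 6, 7, 8, 9 from 8; equally steps 1, 2, 3, 7, 8, 9 from 1).

Steps most likely to fail

1. Step 7. The donor-substituted alkyne may be too sluggish a dienophile at a temperature that the ynol ether tolerates. Fragmentation of the ethoxyalkyne to a ketene, hydrolysis of the silyl ketene acetal, or arrest at the open-chain Michael stage could then outrun ring closure. The fallback uses known chemistry, sets out from 10 and comes back at 18. Saponification of 10 (LiOH, THF/H2O) should give 3-(2,2-dimethylchroman-6-yl)propanoic acid F1. Friedel–Crafts acylation of purchased phloroglucinol (benzene-1,3,5-triol) with F1 in BF3·OEt2 at 80 °C should give 3-(2,2-dimethylchroman-6-yl)-1-(2,4,6-trihydroxyphenyl)propan-1-one F2. Acid-catalysed prenylation and cyclisation of F2 with isoprene 9 (H3PO4, toluene) should then close ring D onto the hydroxyl para to the ketone and give 18. The 8-acyl isomer, from closure onto a hydroxyl beside the ketone, would have to be separated.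

2. Step 8. Premature loss of the silyl group would turn O7 into a boron phenoxide that ties up the carbonyl, so that the ethoxy group loses its chelation assistance and the cleavage stalls. Forcing it would invite ionisation of the tertiary chroman ethers. The fallback exchanges the protecting group on O7, sets out from 16 and comes back at 18. Desilylation (Bu4NF, AcOH, THF) should give 1-(5-ethoxy-7-hydroxy-2,2-dimethylchroman-6-yl)-3-(2,2-dimethylchroman-6-yl)propan-1-one F3. Acetylation (Ac2O, pyridine, DMAP) should give 5-ethoxy-6-[3-(2,2-dimethylchroman-6-yl)propanoyl]-2,2-dimethylchroman-7-yl acetate F4, whose ester is inert to BCl3 at low temperature and leaves the ketone free to chelate. BCl3 (CH2Cl2, −78 → 0 °C) should then give 6-[3-(2,2-dimethylchroman-6-yl)propanoyl]-5-hydroxy-2,2-dimethylchroman-7-yl acetate F5, and methanolysis (K2CO3, MeOH) should give 18.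

3. Step 6. On release of the ynone the liberated N,O-dimethylhydroxylamine can add in conjugate fashion, and an acidic quench can hydrate the ynol ether to a β-keto ester. The fallback avoids the amide, sets out from 10 and comes back at 14. Reduction of 10 (iBu2AlH, toluene, −78 °C) should give 3-(2,2-dimethylchroman-6-yl)propanal F6. Addition of lithium ethoxyacetylide 13 (THF, −78 °C) should give racemic 5-(2,2-dimethylchroman-6-yl)-1-ethoxypent-1-yn-3-ol F7. Oxidation of the propargylic alcohol with MnO2 (CH2Cl2, rt) under neutral, amine-free conditions should give 14.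

Further compounds
F1 | step 7 | 3-(2,2-dimethylchroman-6-yl)propanoic acid | OC(=O)CCc1ccc2OC(C)(C)CCc2c1
F2 | step 7 | 3-(2,2-dimethylchroman-6-yl)-1-(2,4,6-trihydroxyphenyl)propan-1-one | O=C(CCc1ccc2OC(C)(C)CCc2c1)c1c(O)cc(O)cc1O
F3 | step 8 | 1-(5-ethoxy-7-hydroxy-2,2-dimethylchroman-6-yl)-3-(2,2-dimethylchroman-6-yl)propan-1-one | CCOc1c(C(=O)CCc2ccc3OC(C)(C)CCc3c2)c(O)cc2OC(C)(C)CCc12
F4 | step 8 | 5-ethoxy-6-[3-(2,2-dimethylchroman-6-yl)propanoyl]-2,2-dimethylchroman-7-yl acetate | CCOc1c(C(=O)CCc2ccc3OC(C)(C)CCc3c2)c(OC(C)=O)cc2OC(C)(C)CCc12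
F5 | step 8 | 6-[3-(2,2-dimethylchroman-6-yl)propanoyl]-5-hydroxy-2,2-dimethylchroman-7-yl acetate | CC(=O)Oc1cc2OC(C)(C)CCc2c(O)c1C(=O)CCc1ccc2OC(C)(C)CCc2c1
F6 | step 6 | 3-(2,2-dimethylchroman-6-yl)propanal | O=CCCc1ccc2OC(C)(C)CCc2c1
F7 | step 6 | 5-(2,2-dimethylchroman-6-yl)-1-ethoxypent-1-yn-3-ol (racemic) | CCOC#CC(O)CCc1ccc2OC(C)(C)CCc2c1
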